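**Strategy.** Gentiside E is disconnected at the C1–C6 bond of its benzene ring, because the catechol ring is the aromatic tautomer of a cyclised, dehydrated open-chain keto-aldehyde. Arene carbons C3–C6 are the four carbons of a furan (a masked Z-1,4-dicarbonyl), C2 is the former formyl carbon of furfural, and C1 with the ester carbonyl is a bromoacetate unit. One operation on the Achmatowicz pyranone, octadecyl 2-(6-hydroxy-3-oxo-3,6-dihydro-2H-pyran-2-yl)acetate, opens the lactol, shifts the α-ketol, closes the carbocycle by Knoevenagel condensation and aromatises with loss of one water, without any redox reagent. The precursor arises in three known steps from 1-octadecanol, bromoacetyl bromide and furfural.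

Key step: step 4

Atom labels: arene numbering of the target is used throughout (C1 bears the ester, C2 and C3 the hydroxyls). In the pyranone precursor the ring carbons C2–C6 carry the same numbers, and C1 is the side-chain methylene.

Assumption: the furyl carbinol and the pyranone are carried as racemates (the pyranone as its anomeric mixture), since both stereocentres vanish in step 4; the pyranone needs no redesign, because the ketol shift in step 4 supplies the second activating group at C1.

Step 1
Reactants: 1 1-octadecanol; 2 bromoacetyl bromide
Product: 3 octadecyl 2-bromoacetate
Conditions: pyridine (1.1 equiv), CH2Cl2, 0 °C to rt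
Reagents that add atoms: none
Why: O-acylation of a primary alcohol by an acyl bromide under pyridine is fast at 0 °C, and the acyl bromide reacts far faster than the alkyl bromide, so the bromomethyl group survives.

Step 2
Reactants: 3 octadecyl 2-bromoacetate; 4 furfural
Product: 6 octadecyl 3-(furan-2-yl)-3-hydroxypropanoate (racemic), via Reformatsky reagent 5 (not isolated)
Conditions: Zn dust (TMSCl-activated), THF, 40 °C; then sat. aq. NH4Cl, 0 °C
Reagents that add atoms: none
Why: Reformatsky reaction: zinc inserts into the C–Br bond of 3 to give the zinc enolate 5, which adds to the non-enolisable aldehyde 4 without attacking the ester; the carbinol centre forms without control (racemic), which is immaterial because step 4 destroys it, and the near-neutral quench avoids dehydration of the furyl carbinol.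

Step 3
Reactants: 6 octadecyl 3-(furan-2-yl)-3-hydroxypropanoate
Product: 8 octadecyl 2-(6-hydroxy-3-oxo-3,6-dihydro-2H-pyran-2-yl)acetate (racemic; anomeric mixture), via dihydrofuran diol 7 (not isolated)
Conditions: NBS, NaHCO3, THF/H2O (4:1), 0 °C; product used promptly
Reagents that add atoms: water, O
Why: Achmatowicz rearrangement: NBS brominates the unsubstituted α-position of the 2-furylcarbinol, water traps the resulting oxocarbenium and then displaces the α-bromo ether bromide to give the cyclic bis-hemiacetal 7, which loses water and exchanges its five-membered hemiketal for the six-membered lactol 8 by ring–chain tautomerism as the carbinol oxygen captures the aldehyde carbon; the anomeric centre forms as a mixture and C2 stays racemic, neither of which matters later.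

Step 4
Reactants: 8 octadecyl 2-(6-hydroxy-3-oxo-3,6-dihydro-2H-pyran-2-yl)acetate
Product: 12 Gentiside E (octadecyl 2,3-dihydroxybenzoate), via open-chain keto-enal 9 (not isolated), via transposed β-keto ester 10 (not isolated), via hydroxy-dienone 11 (not isolated)
Conditions: piperidine (20 mol %), AcOH (20 mol %), 4 Å MS, degassed toluene, 60 °C, Ar
Reagents that add atoms: none
Why: Proposed new method: the amine buffer should hold lactol 8 in equilibrium with its open (Z)-keto-enal 9, transpose the C3-keto/C2-hydroxy α-ketol of 9 through the conjugated enediol to the C2-keto isomer 10, in which C1 is a β-keto ester methylene, and then condense C1 with the piperidine iminium of the C6 aldehyde (intramolecular Knoevenagel, new bond C1–C6), after which loss of water gives dienone 11, the keto tautomer of the catechol, which enolises irreversibly to 12. The closest known reaction types are the ammonia-mediated recyclisation of 2-acylfurans to 3-hydroxypyridines and the hydrothermal conversion of 5-(hydroxymethyl)furfural into 1,2,4-benzenetriol, both of which open a furan-derived 1,4-dicarbonyl and re-close it to a six-membered aromatic ring, while the individual events (Lobry de Bruyn–Alberda van Ekenstein ketol transposition, amine-catalysed Knoevenagel condensation, keto–enol aromatisation of a cyclohexadienone) are each standard. The benzene ring closes in a 6-exo-trig mode at C6 (6-enolendo-exo-trig for the C1=C2 enol of the keto ester), the C6=N+ or C6=O bond lying outside the forming ring, which is a favoured closure. No stereocentre is created and both stereocentres of 8 are erased, so nothing has to be controlled. The step needs C1–C6 closure to win over the five-ring aldol from C2 to C6 (hydroxycyclopentenone), cyclodehydration of the 4-hydroxy-enal in 10 to a furan, and Z-to-E isomerisation; the Z-alkene inherited from the pyranone ring keeps C6 within bonding distance of C1, C1 is the only doubly activated carbon once the ketol has shifted, the competing aldol and lactol formations are reversible, and aromatisation is an irreversible sink that needs no oxidant or reductant because 8 and 12 differ only by one molecule of water.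

**Compound list**

1 | 1-octadecanol | CCCCCCCCCCCCCCCCCCO | starting material
2 | bromoacetyl bromide | BrCC(=O)Br | starting material
3 | octadecyl 2-bromoacetate | CCCCCCCCCCCCCCCCCCOC(=O)CBr | intermediate
4 | furfural (furan-2-carbaldehyde) | O=Cc1ccco1 | starting material
5 | bromo(2-octadecyloxy-2-oxoethyl)zinc, BrZnCH2CO2C18H37 (Reformatsky reagent) | CCCCCCCCCCCCCCCCCCOC(=O)C[Zn]Br | intermediate (not isolated)
6 | octadecyl 3-(furan-2-yl)-3-hydroxypropanoate (racemic) | CCCCCCCCCCCCCCCCCCOC(=O)CC(O)c1ccco1 | intermediate
7 | octadecyl 3-(2,5-dihydroxy-2,5-dihydrofuran-2-yl)-3-hydroxypropanoate (cyclic bis-hemiacetal; mixture of diastereomers) | CCCCCCCCCCCCCCCCCCOC(=O)CC(O)C1(O)C=CC(O)O1 | intermediate (not isolated)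
8 | octadecyl 2-(6-hydroxy-3-oxo-3,6-dihydro-2H-pyran-2-yl)acetate (racemic; anomeric mixture) | CCCCCCCCCCCCCCCCCCOC(=O)CC1OC(O)C=CC1=O | intermediate
9 | octadecyl (Z)-3-hydroxy-4,7-dioxohept-5-enoate (racemic; open-chain tautomer of 8) | CCCCCCCCCCCCCCCCCCOC(=O)CC(O)C(=O)/C=C\C=O | intermediate (not isolated)
10 | octadecyl (Z)-4-hydroxy-3,7-dioxohept-5-enoate (racemic) | CCCCCCCCCCCCCCCCCCOC(=O)CC(=O)C(O)/C=C\C=O | intermediate (not isolated)
11 | octadecyl 5-hydroxy-6-oxocyclohexa-1,3-diene-1-carboxylate (racemic) | CCCCCCCCCCCCCCCCCCOC(=O)C1=CC=CC(O)C1=O | intermediate (not isolated)
12 | Gentiside E, octadecyl 2,3-dihydroxybenzoate (no stereocentre) | CCCCCCCCCCCCCCCCCCOC(=O)c1cccc(O)c1O | target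

**Step count.** Total: 4 steps. Longest linear sequence: 4 steps (1 → 3 → 6 → 8 → 12).

**Steps most likely to fail**

1. Step 4 (new method). The opened keto-enal may divert before C1 is activated or before it reaches C6. The possible diversions are the reversible five-ring aldol that ends in a hydroxycyclopentenone, cyclodehydration of the transposed 4-hydroxy-enal back to a furan, Z-to-E isomerisation that separates C1 from C6, β-elimination of the C2 hydroxyl before the ketol shifts, and amine-mediated oligomerisation. The fallback gives up the ring construction and uses known ester formation on a preformed catechol acid. It sets out from 1 and returns at 12. Appel bromination of 1 (CBr4, PPh3, CH2Cl2, 0 °C) should give 1-bromooctadecane F1. Commercial 2,3-dihydroxybenzoic acid (O=C(O)c1cccc(O)c1O) is then O-alkylated at the carboxylate with F1 (KHCO3, DMF, 60 °C, Ar). The bicarbonate ionises only the carboxylic acid, so the catechol hydroxyls should remain free and 12 results directly.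

2. Step 3. Over-bromination of the furan or of the product enone, poor mixing of the waxy C18 substrate with the aqueous phase, and loss of the sensitive lactol on work-up or silica may erode the oxidation. The fallback separates oxidation from hydrolysis. It sets out from 6 and returns at 8. Oxidative methoxylation of 6 (Br2, MeOH, Na2CO3, −40 °C) should give octadecyl 3-(2,5-dimethoxy-2,5-dihydrofuran-2-yl)-3-hydroxypropanoate F2 as a diastereomer mixture, a stable and fully organic-soluble bis-acetal that can be purified. Mild acid hydrolysis (1 % aq. H2SO4, THF, rt) then unmasks the keto-enal, which closes to 8.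

3. Step 2. Erratic zinc insertion, self-condensation of the bromoester, or dehydration and retro-aldol cleavage of the furyl carbinol during work-up may limit the Reformatsky addition. The fallback is a preformed lithium enolate aldol. It sets out from 1 and returns at 6. Acetylation of 1 (Ac2O, pyridine, DMAP cat., CH2Cl2, rt) should give octadecyl acetate F3. Deprotonation with commercial LiN(iPr)2 (THF, −78 °C), addition of 4 and a cold AcOH quench should then deliver 6 without any zinc chemistry.

**Further compounds**

F1 | step 4 | 1-bromooctadecane | CCCCCCCCCCCCCCCCCCBr
F2 | step 3 | octadecyl 3-(2,5-dimethoxy-2,5-dihydrofuran-2-yl)-3-hydroxypropanoate (mixture of diastereomers) | CCCCCCCCCCCCCCCCCCOC(=O)CC(O)C1(OC)C=CC(OC)O1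
F3 | step 2 | octadecyl acetate | CCCCCCCCCCCCCCCCCCOC(C)=O
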